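The benzene ring of the coumarin (C4a, C5, C6, C7, C8, C8a) is a 2-aryl resorcinol: C8, which carries flavone C6, sits between the oxygen-bearing C7 and C8a. The route therefore does not couple two crowded arenes but grows that ring onto the flavone. A Danheiser benzannulation of cyclobutenone with 6-(ethoxyethynyl)-5,7,4'-trimethoxyflavone, made from apigenin through its 6-iodide, forms C8–C8a, C6–C7 and C4a–C8a in one operation and delivers the resorcinol with its two oxygens already differentiated (free OH at the future O1, OEt at C7). The free phenol then directs formylation; Wittig–lactonization and BBr3 finish the target.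

Key step: step 6

Assumption: the target SMILES carries no stereodescriptor, so the hindered biaryl axis is left undefined (racemic if rotation is slow), and 3-bromocyclobutanone is taken as a purchased compound.

Step 1
Reactants: 1 apigenin
Product: 2 5-hydroxy-7,4'-dimethoxyflavone
Conditions: Me2SO4 (2.1 equiv), K2CO3, acetone, reflux
Reagents that add atoms: dimethyl sulfate, COS(=O)(=O)OC
Why: Williamson O-methylation should stop at the 7- and 4'-hydroxyls because the 5-hydroxyl is held in a hydrogen bond to the C4 carbonyl and is far less nucleophilic.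

Step 2
Reactants: 2 5-hydroxy-7,4'-dimethoxyflavone
Product: 3 5-hydroxy-6-iodo-7,4'-dimethoxyflavone
Conditions: BnMe3N·ICl2 (1.1 equiv), CaCO3, CH2Cl2–MeOH, rt
Reagents that add atoms: benzyltrimethylammonium dichloroiodate, C[N+](C)(C)Cc1ccccc1.Cl[I-]Cl
Why: Electrophilic aromatic iodination in which the free 5-hydroxyl directs the iodine to its ortho carbon C6 instead of C8, the established outcome for 5-hydroxy-7-alkoxyflavones with this reagent, while CaCO3 takes up the HCl.

Step 3
Reactants: 3 5-hydroxy-6-iodo-7,4'-dimethoxyflavone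
Product: 4 6-iodo-5,7,4'-trimethoxyflavone
Conditions: Me2SO4 (excess), K2CO3, acetone, prolonged reflux
Reagents that add atoms: dimethyl sulfate, COS(=O)(=O)OC
Why: Williamson methylation under forcing conditions should cap the chelated, iodine-flanked 5-hydroxyl, which must be masked because a free ortho phenol would add across the ynol ether to be placed at C6.

Step 4
Reactants: 4 6-iodo-5,7,4'-trimethoxyflavone; 5 ethoxyacetylene
Product: 8 6-(ethoxyethynyl)-5,7,4'-trimethoxyflavone, via lithium ethoxyacetylide 6 (not isolated), via ethoxyethynylzinc chloride 7 (not isolated)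
Conditions: 5, n-BuLi, THF, −78 °C; ZnCl2, −78 to 0 °C; then 4, Pd(PPh3)4 (5 mol%), THF, rt to 45 °C; NaHCO3 work-up
Reagents that add atoms: none
Why: Negishi cross-coupling, in which the alkynylzinc chloride transfers its sp carbon to the aryl–palladium iodide formed by oxidative addition of zerovalent palladium, should tolerate the flavone enone because the zinc reagent is too mild to add to it.

Step 5
Reactants: 9 3-bromocyclobutanone
Product: 10 cyclobut-2-en-1-one
Conditions: n-Bu3N, neat, rt; vacuum transfer into a −78 °C trap; kept as a cold toluene solution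
Reagents that add atoms: none
Why: Amine-promoted dehydrobromination (E1cB) of the β-bromo ketone is the established access to the parent cyclobutenone, which should be kept cold and dilute because it polymerises when neat.

Step 6
Reactants: 8 6-(ethoxyethynyl)-5,7,4'-trimethoxyflavone; 10 cyclobut-2-en-1-one
Product: 15 6-(2-ethoxy-6-hydroxyphenyl)-5,7,4'-trimethoxyflavone, via vinylketene 11 (not isolated), via 4-vinylcyclobutenone adduct 12 (not isolated), via dienylketene 13 (not isolated), via cyclohexa-2,4-dienone tautomer 14 (not isolated)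
Conditions: 10 (3 equiv, in portions), toluene, 80 °C, sealed tube; then K2CO3, MeOH, rt
Reagents that add atoms: none
Why: At 80 °C 10 should open in a four-electron conrotatory electrocyclic step to vinylketene 11, whose carbonyl carbon is attacked by the aryl-bearing carbon of 8 in a [2+2] cycloaddition to give 12; reversible four-electron opening of 12 gives dienylketene 13, which closes to dienone 14 and tautomerises to phenol 15. The closest known reaction is the Danheiser benzannulation of cyclobutenones with alkoxyalkynes, applied here to an ynol ether that carries a 2,6-dimethoxyaryl group. The single new ring, the future coumarin carbocycle, is closed by a thermally allowed disrotatory six-electron electrocyclization that makes C4a–C8a (the old C1–C4 bond of cyclobutenone, cut in the first opening and re-made here), after the cycloaddition has made C8–C8a and C6–C7. No stereocentre is created in 15: the sp3 carbon of 12 is racemic and becomes planar in 13, and only the geometry of 13 with the vinyl group cis to the ketene carbon cyclises, the other returning to 12. The step needs full regioselectivity in the [2+2] event, which the ethoxy oxygen secures by making the flavonyl-bearing alkyne carbon the nucleophile, so that this carbon ends up between C–OH and C–OEt. The bath is held at 80 °C to avoid retro-ene loss of ethylene from the ynol ether, and the basic methanol treatment should return any product that excess ketene has O-acylated.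

Step 7
Reactants: 15 6-(2-ethoxy-6-hydroxyphenyl)-5,7,4'-trimethoxyflavone
Product: 17 4-ethoxy-2-hydroxy-3-(5,7,4'-trimethoxyflavon-6-yl)benzaldehyde, via hydroxymethylphenol 16 (not isolated)
Conditions: MgCl2, Et3N, (CH2O)n, MeCN, reflux; aq. HCl work-up
Reagents that add atoms: paraformaldehyde (reacts as formaldehyde), C=O
Why: In this magnesium-mediated ortho-formylation (Casnati–Skattebøl) the magnesium phenoxide of 15 should deliver formaldehyde to its only free ortho carbon to give 16, which is oxidised in place by hydride transfer to a second formaldehyde, so that neither the ethylated oxygen nor the phenol-free flavone can direct a competing attack.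

Step 8
Reactants: 17 4-ethoxy-2-hydroxy-3-(5,7,4'-trimethoxyflavon-6-yl)benzaldehyde; 18 ethyl (triphenylphosphoranylidene)acetate
Product: 21 7-ethoxy-8-(5,7,4'-trimethoxyflavon-6-yl)coumarin, via E-cinnamate ester 19 (not isolated), via Z-cinnamate ester 20 (not isolated)
Conditions: 18 (1.5 equiv), N,N-diethylaniline, reflux (about 215 °C), N2
Reagents that add atoms: none
Why: Wittig olefination with the stabilised ylide should give mainly 19, which at this temperature equilibrates to 20 and lactonises with loss of ethanol, the standard one-pot conversion of salicylaldehydes into 3,4-unsubstituted coumarins.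

Step 9
Reactants: 21 7-ethoxy-8-(5,7,4'-trimethoxyflavon-6-yl)coumarin
Product: 22 5,7-dihydroxy-6-(7-hydroxy-2-oxo-2H-chromen-8-yl)-2-(4-hydroxyphenyl)-4H-chromen-4-one (CNP0223343.0)
Conditions: BBr3 (excess), CH2Cl2, −78 °C to rt, then 40 °C; H2O quench
Reagents that add atoms: none
Why: Lewis-acid-mediated SN2 dealkylation of aryl alkyl ethers by BBr3 should cleave the three methyl ethers and the ethyl ether, while the coumarin lactone and the flavone pyranone only complex reversibly and are returned on aqueous work-up.

Compound list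
1 | apigenin (5,7,4'-trihydroxyflavone) | O=c1cc(-c2ccc(O)cc2)oc2cc(O)cc(O)c12 | starting material
2 | 5-hydroxy-7,4'-dimethoxyflavone | O=c1cc(-c2ccc(OC)cc2)oc2cc(OC)cc(O)c12 | intermediate
3 | 5-hydroxy-6-iodo-7,4'-dimethoxyflavone | O=c1cc(-c2ccc(OC)cc2)oc2cc(OC)c(I)c(O)c12 | intermediate
4 | 6-iodo-5,7,4'-trimethoxyflavone | O=c1cc(-c2ccc(OC)cc2)oc2cc(OC)c(I)c(OC)c12 | intermediate
5 | ethoxyacetylene | C#COCC | starting material
6 | lithium ethoxyacetylide | CCOC#C[Li] | intermediate
7 | ethoxyethynylzinc chloride | CCOC#C[Zn]Cl | intermediate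
8 | 6-(ethoxyethynyl)-5,7,4'-trimethoxyflavone | CCOC#Cc1c(OC)cc2oc(-c3ccc(OC)cc3)cc(=O)c2c1OC | intermediate
9 | 3-bromocyclobutanone | O=C1CC(Br)C1 | starting material
10 | cyclobut-2-en-1-one | O=C1C=CC1 | intermediate
11 | vinylketene (buta-1,3-dien-1-one) | C=CC=C=O | intermediate
12 | 3-ethoxy-2-(5,7,4'-trimethoxyflavon-6-yl)-4-vinylcyclobut-2-en-1-one (racemic) | C=CC1C(=O)C(c2c(OC)cc3oc(-c4ccc(OC)cc4)cc(=O)c3c2OC)=C1OCC | intermediate
13 | (3E)-3-ethoxy-2-(5,7,4'-trimethoxyflavon-6-yl)hexa-1,3,5-trien-1-one (vinyl group cis to the ketene carbon) | C=C/C=C(\C(=C=O)c1c(OC)cc2oc(-c3ccc(OC)cc3)cc(=O)c2c1OC)OCC | intermediate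
14 | 3-ethoxy-2-(5,7,4'-trimethoxyflavon-6-yl)cyclohexa-2,4-dien-1-one | O=C1CC=CC(OCC)=C1c1c(OC)cc2oc(-c3ccc(OC)cc3)cc(=O)c2c1OC | intermediate
15 | 6-(2-ethoxy-6-hydroxyphenyl)-5,7,4'-trimethoxyflavone | CCOc1cccc(O)c1-c1c(OC)cc2oc(-c3ccc(OC)cc3)cc(=O)c2c1OC | intermediate
16 | 6-[6-ethoxy-2-hydroxy-3-(hydroxymethyl)phenyl]-5,7,4'-trimethoxyflavone | CCOc1ccc(CO)c(O)c1-c1c(OC)cc2oc(-c3ccc(OC)cc3)cc(=O)c2c1OC | intermediate
17 | 4-ethoxy-2-hydroxy-3-(5,7,4'-trimethoxyflavon-6-yl)benzaldehyde | CCOc1ccc(C=O)c(O)c1-c1c(OC)cc2oc(-c3ccc(OC)cc3)cc(=O)c2c1OC | intermediate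
18 | ethyl (triphenylphosphoranylidene)acetate | CCOC(=O)C=P(c1ccccc1)(c1ccccc1)c1ccccc1 | starting material
19 | ethyl (E)-3-[4-ethoxy-2-hydroxy-3-(5,7,4'-trimethoxyflavon-6-yl)phenyl]prop-2-enoate | CCOC(=O)/C=C/c1ccc(OCC)c(-c2c(OC)cc3oc(-c4ccc(OC)cc4)cc(=O)c3c2OC)c1O | intermediate
20 | ethyl (Z)-3-[4-ethoxy-2-hydroxy-3-(5,7,4'-trimethoxyflavon-6-yl)phenyl]prop-2-enoate | CCOC(=O)/C=C\c1ccc(OCC)c(-c2c(OC)cc3oc(-c4ccc(OC)cc4)cc(=O)c3c2OC)c1O | intermediate
21 | 7-ethoxy-8-(5,7,4'-trimethoxyflavon-6-yl)coumarin | CCOc1ccc2ccc(=O)oc2c1-c1c(OC)cc2oc(-c3ccc(OC)cc3)cc(=O)c2c1OC | intermediate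
22 | 5,7-dihydroxy-6-(7-hydroxy-2-oxo-2H-chromen-8-yl)-2-(4-hydroxyphenyl)-4H-chromen-4-one (CNP0223343.0) | O=c1ccc2ccc(O)c(-c3c(O)cc4oc(-c5ccc(O)cc5)cc(=O)c4c3O)c2o1 | target

Total step count: 9. Longest linear sequence: 8 steps (steps 1, 2, 3, 4, 6, 7, 8, 9 from apigenin; step 5 is the one-step side branch to cyclobutenone).

Steps most likely to fail

Step 6. Capture of the vinylketene at an alkyne carbon flanked by two ortho-methoxy groups may be slower than oligomerisation of the ketene and of cyclobutenone, or than thermal loss of ethylene from the ynol ether, so that conversion stalls. The fallback sets out from 4 and comes back at 15, building the biaryl bond by cross-coupling. Purchased 3-ethoxyphenol would be protected (MOMCl, i-Pr2NEt, CH2Cl2) as 1-ethoxy-3-(methoxymethoxy)benzene F1. Directed ortho-lithiation between the two oxygens (n-BuLi, THF, 0 °C) and a B(OMe)3 quench should give [2-ethoxy-6-(methoxymethoxy)phenyl]boronic acid F2. Suzuki–Miyaura coupling of F2 with 4 (Pd(OAc)2, SPhos, K3PO4, toluene–water, 100 °C) should give 6-[2-ethoxy-6-(methoxymethoxy)phenyl]-5,7,4'-trimethoxyflavone F3, and HCl in MeOH would remove the acetal to give 15.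

Step 4. Oxidative addition and transmetalation at the di-ortho-substituted, electron-rich iodide may be sluggish, and the acid-labile ynol ether may hydrate to the arylacetic ester during work-up or chromatography. The fallback sets out from 5 and 4 and comes back at 8, using a preformed, purified tin reagent under neutral conditions. Ethoxyacetylene 5 would be lithiated and quenched with Bu3SnCl to give tributyl(ethoxyethynyl)stannane F4, which is distilled. Stille coupling of F4 with 4 (Pd(PPh3)4, CuI, DMF, 60 °C), followed by filtration through triethylamine-deactivated silica, should give 8.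

Step 7. Crowding of the magnesium phenoxide by the neighbouring flavonyl group may stop the reaction at low conversion or at the hydroxymethyl stage. The fallback sets out from 15 and comes back at 21, so it bypasses steps 7 and 8. Steglich esterification of 15 with propiolic acid (DCC, CH2Cl2, 0 °C) would give 3-ethoxy-2-(5,7,4'-trimethoxyflavon-6-yl)phenyl propiolate F5. Intramolecular hydroarylation of the tethered alkyne catalysed by Pd(OAc)2 (TFA–CH2Cl2, rt) should then close the lactone onto the only free ortho carbon, which is also para to the ethoxy group, and give 21.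

Further compounds
F1 | step 6 | 1-ethoxy-3-(methoxymethoxy)benzene | CCOc1cccc(OCOC)c1
F2 | step 6 | [2-ethoxy-6-(methoxymethoxy)phenyl]boronic acid | CCOc1cccc(OCOC)c1B(O)O
F3 | step 6 | 6-[2-ethoxy-6-(methoxymethoxy)phenyl]-5,7,4'-trimethoxyflavone | CCOc1cccc(OCOC)c1-c1c(OC)cc2oc(-c3ccc(OC)cc3)cc(=O)c2c1OC
F4 | step 4 | tributyl(ethoxyethynyl)stannane | CCOC#C[Sn](CCCC)(CCCC)CCCC
F5 | step 7 | 3-ethoxy-2-(5,7,4'-trimethoxyflavon-6-yl)phenyl propiolate | C#CC(=O)Oc1cccc(OCC)c1-c1c(OC)cc2oc(-c3ccc(OC)cc3)cc(=O)c2c1OC
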